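Second substrate is the charge I am asked about, and no run has changed it yet.

the same everywhere: starting material 1.5 M

| flask | second substrate | free catalyst | remark |
|---|---|---|---|
| Thursday's | 0.75 M | 38 mM | the very flask that is asked about, followed so far |
| Sunday's | 0.75 M | 76 mM | run made earlier |
| flask | 0.750 M | 38 mM |  |

- Thursday's (time / h: target / %, starting material / %): 2.00: 1.5, 96.5; 5.00: 4.5, 94.9; 10.0: 11.0, 87.1; 15.0: 14.9, 81.7
- Sunday's (time / d: target / %, starting material / %): 0.833: 42.7, 53.3; 1.67: 72.7, 26.3; 2.50: 90.3, 7.4; 4.00: 97.7, 1.2

(each reading ± 1 percentage point)

- what is bound to the catalyst counts as converted
- no earlier run changes the charge of second substrate; that part of a forecast is a guess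

- apparent order in second substrate when 5.0% of the starting material are converted (percent change of the rate of making target for one percent more second substrate charged)
- factor on the rate of making target when 5.0% of the starting material are converted if second substrate is charged twice over

I turn the question round. Suppose second substrate were a reagent used up in making target, one way in which more of it could raise the rate; then its charge would cap the target. Sunday's last reading gives 1.95 for Y, the moles of target made per mole of second substrate charged. A one-to-one partner would be the limiting reagent and hold Y at 1, and Sunday's Y stands above that, so second substrate is no such partner. A two-to-one partner still passes, since Sunday's Y lies under 2, but such a partner must have lost the share Y/2 of its charge, and no run measured second substrate. My own guess is that it stays out of the making of target, with order 0 and factor 1. The forecast instead allows that “about two starting material are used per second substrate”, calls its choice a guess, and gives an order of 0.5 and a factor of 1.4, above my factor.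

The flask gives an order of −0.16 and a factor of 0.861, so twice the second substrate lowers the rate of making target.

    starting material + free catalyst ⇌ catalyst intermediate A (K = 75.0 /M, k = 3.05 × 10⁻⁴ /M/s)
    catalyst intermediate A → free catalyst + target (k = 2.34 × 10⁻⁴ /s)
    second substrate + free catalyst ⇌ catalyst intermediate B (K = 2.00 /M, k = 2.95 × 10⁻⁴ /M/s)
    catalyst intermediate B → free catalyst + second product (k = 2.43 × 10⁻⁴ /s)

At 5.00 d Thursday's flask has Y = 1.82, so a two-to-one partner would have lost 91.0% of its charge, yet the flask has lost 77.8% of its second substrate. Starting material and second substrate draw on the same free catalyst, and at the start of this flask starting material uses it 2.1 times as fast, forward steps alone. At 0.500 d in this flask catalyst intermediate A holds 52.2% of the catalyst and catalyst intermediate B holds 16.2%.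

(The earlier runs and the new flask are simulated on assumed constants, and the scatter is random.)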